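(The readings are calculated with made-up constants; scatter was added.)

6 questions hang on one: how does the loss of free monomer follow the charge of initiator? The decision waits on it. We want monomer in chains ahead of free monomer at 15 min, and spring has the smallest charge. Can we charge spring, or must we pay for more?

| flask | free monomer | initiator | remark | time |
|---|---|---|---|---|
| Wednesday's | 2 M | 18 mM | run made earlier |  |
| spring | 2.0 M | 10 mM |  | 15 min |
| noon | 2.0 M | 12 mM |  | 15 min |
| summer | 2.0 M | 14 mM |  | 15 min |

Wednesday's run (percent of the free monomer charged)

| time / min | free monomer / % | monomer in chains / % | over-reaction product / % |
|---|---|---|---|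
| 0.833 | 92.9 | 7.6 | 0.1 |
| 1.50 | 87.0 | 11.0 | 0.5 |
| 3.00 | 79.8 | 22.6 | 1.2 |
| 6.00 | 58.5 | 38.3 | 2.0 |
| 10.0 | 41.0 | 49.6 | 6.1 |

(scatter of a reading: 1 percentage point)

- which of these there is most of at the end, counted by the free monomer in it, spring (over-reaction product / monomer in chains / free monomer)
- which of these there is most of at the end, counted by the free monomer in it, noon (over-reaction product / monomer in chains / free monomer)
- which of these there is most of at the end, counted by the free monomer in it, summer (over-reaction product / monomer in chains / free monomer)
- final amount of the leader among these, as a percentage of the free monomer charged, in spring
- final amount of the leader among these, as a percentage of the free monomer charged, in noon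
- final amount of the leader among these, as a percentage of the free monomer charged, in summer

- no earlier run changes the charge of initiator; that part of a forecast is a guess

Wednesday's run gives the loss constant of free monomer, a pseudo-first-order constant:

0.0892 min⁻¹ from the reading at 10.0 min

The reading at 6.00 min gives 0.0894 min⁻¹, so the decay looks first-order. But no earlier run varies the initiator, so the link to the charge is our assumption. We suppose that growing radicals are made in step with initiator and lost in pairs. Making and loss then balance at a level that follows the root of the charge:

free monomer left = exp(−constant × time × √(charge / Wednesday's charge))

This leaves 36.9% in spring and 30.7% in summer. We allow over-reaction product of 12.2%, twice Wednesday's last reading. Spring then holds 50.9% in chains, more than its free monomer. So we charge spring.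

The forecast differs. It scales the constant with the charge itself and names free monomer as spring's leader at 48%, with monomer in chains leading at 51% in noon and 55% in summer. It adds: “A weaker initiator order would flip the leader to chains”.

The flasks give monomer in chains as leader in spring at 50.3%, with 53.0% in noon and 55.3% in summer.

    initiator → 2 initiating radical (k = 2.60 × 10⁻⁴ s⁻¹)
    free monomer + initiating radical → growing radical + monomer in chains (k = 2.60 × 10⁵ M⁻¹ s⁻¹)
    free monomer + growing radical → monomer in chains + growing radical, rate k3*[growing radical]*[free monomer] (k = 4700 M⁻¹ s⁻¹)
    2 growing radical → dead chain (k = 4.90 × 10⁷ M⁻¹ s⁻¹)
    monomer in chains → over-reaction product (k = 3.50 × 10⁻⁴ s⁻¹)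

Spring holds 39.7% of free monomer, against our 36.9%. Growing radical at the end stands at 2.05 × 10⁻⁷ M in spring and 2.42 × 10⁻⁷ M in summer, a ratio of 1.18. The root of the ratio of the charges is 1.18, and the plain ratio of the charges is 1.40. In the run without the step from 2 growing radical to dead chain, the gap in monomer in chains between summer and spring falls from 5 percentage points to −0.032 points, the largest single effect on that gap.

For the neighbour of summer charged with 3.50 mM, the rule leaves 55.4% of free monomer at 15 min. The flask holds 58.0%, and free monomer leads there.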